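## The problem

The target joins two flavonoid units through one carbon–carbon bond. C3 of a 5,7-dihydroxy-2-(4-hydroxyphenyl)chroman-4-one (a naringenin-type flavanone) is bonded to C3' of a 5,4'-dihydroxy-7-methoxyflavone, so ring B of the flavone is also the 3-aryl group of the flavanone and carries a free hydroxyl next to the linking bond. The only stereocentres are C2 (S) and C3 (R) of the flavanone, trans on ring C. C3 lies between the ketone and an aryl group and epimerises easily. It settles trans to the C2 aryl group with both aryl groups equatorial, so C2 can control C3 but not the reverse, and only C2 needs absolute control. C2 is a benzylic aryl ether β to the ketone and is lost by ring opening to the chalcone (retro-oxa-Michael) in base or hot acid, so it must be set late and followed only by neutral operations. Five phenols must end free while the C7 oxygen of the flavone stays methylated, the phloroglucinol ring is acidic and electron-rich, and the flavone pyranone is a vinylogous ester that does not tolerate hot hydroxide. The enabling feature is ring A of the flavanone: a symmetric phloroglucinol acylated at C4a by C4, which is a tetraketide folded by Claisen condensation between C4a and C5 with the α-aryl cinnamoyl unit (C4, C3, C2 and their aryl groups) as starter. Because that ring is symmetric, either hydroxyl ortho to the acyl group closes ring C to the same flavanone.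

## Retrosynthesis

**Target 16 to tribenzyl ether 15.** Three O–benzyl bonds are cut. Benzyl is preferred to acetal protection because hydrogenolysis is neutral, so neither C2 nor C3 is exposed to acid or base after being set, and because benzyl ethers survive every earlier step. The forward reaction must only stop before the flavone double bond is touched.

**Flavanone 15 to chalcone 14.** The O1–C2 bond is cut, and with it both stereocentres disappear. The neighbouring cuts (C2–C3, or the C3–aryl bond on a finished flavanone) would form a crowded C–C bond next to an epimerisable centre. The oxa-Michael cut leaves the C3–aryl bond in an open chain. The forward reaction must choose one face at C2 under catalyst control, and C3 then follows by equilibration to trans.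

**Chalcone 14 to pyrone 12, through triketo ester 13.** The C4a–C5 bond of ring A is cut, and the ring unfolds to a poly-β-carbonyl chain masked as a 4-hydroxy-2-pyrone. The alternative, acylation of a preformed phloroglucinol ring at C4–C4a, needs Lewis acid or aryllithium chemistry with ring-A protection and is held in reserve. The pyrone cut replaces ring A by a commodity heterocycle and keeps the chain masked until the folding step. The forward reaction must fold by Claisen and not by aldol condensation and must leave ring C open.

**Pyrone 12 to acid 9 and pyrone 10, through acyl imidazole 11.** The bond between the pyrone side-chain methylene and the ketone carbon is cut. This is an acylation of the dianion of 10 at its methyl carbon, and it reduces the problem to an acrylic acid without enolisable hydrogens. The forward reaction must acylate at carbon and at the carbonyl, not at the β-position.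

**Acid 9 to arylacetic acid 7 and aldehyde 8.** The Cα=Cβ double bond is cut (Perkin condensation). This cut uses a commercial aldehyde and gives the acid directly. The neighbouring cut at the Cα–aryl bond (cross-coupling of a bromoacrylate) is longer and is kept as fallback. The alkene geometry is not critical, since the alkene is consumed in ring closure, but the E acid is expected.

**Acid 7 to ester 6 to bromoflavone 5.** The aryl–CH2 bond is cut: palladium-catalysed coupling of the aryl bromide with a zinc ester enolate, then saponification. This places the acetic acid side chain ortho to the oxygen without any regiochemical question, which electrophilic substitution on a phenylacetic acid would raise.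

**Bromoflavone 5 to chalcone 4 to acetophenone 2 and aldehyde 3; 2 to 1.** The O1–C2 bond of the flavone and its C2–C3 unsaturation come from oxidative cyclisation of a 2'-hydroxychalcone, which itself comes from a Claisen–Schmidt condensation. Acetophenone 1 already holds the methyl ether that must survive to the end, so the 7-methoxy group is never in competition with the phenols.

## Roads not taken

**Alternative 1:** The cut is C2–C3 of ring C. Forward, the α-diazo deoxybenzoin A1 would lose nitrogen at a chiral dirhodium tetracarboxylate catalyst (divalent rhodium), and the carbene at C3 would insert into the benzylic C–H of the ortho 4-siloxybenzyl ether to give the pentasilyl ether A2.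
- Merits: a C–C bond is formed irreversibly and C2 is set in a step that cannot run backwards. In this respect it is stronger than the chosen plan, whose ring closure is reversible.
- Weak points: a carbene flanked by an ortho benzyloxy group is well placed to attack the ether oxygen, and ylide formation with 1,2-shift of the benzyl group would contract the ring. Enantiocontrol of such insertions is best established for aryldiazoacetates closing five-membered rings, not for diazo ketones closing six. Five phenolic silyl ethers, one of them peri to the flavone carbonyl, are fragile. A1 also needs its own acylphloroglucinol synthesis and a diazo transfer.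
- Comparison: the chosen plan answers its weaker stereochemical step with a neutral final deprotection and a recyclable resolution, and every bond-forming step in it has a close precedent.

**Alternative 2:** The cuts are C3–C4 and O1–C2. Forward, the salicyl alcohol A3 would be ionised by a chiral phosphoric acid and captured in a [4+2] sense by the E-stilbene A4 to give the trans-2,3-diarylchroman A5. C4 of A5 must then be oxidised from methylene to ketone before deprotection.
- Merits: this is the most convergent route, and both stereocentres arise in one event, trans by transfer of the stilbene geometry, with no epimerisable ketone present. On convergence and stereochemical directness it is better than the chosen plan.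
- Weak points: the cationic intermediate from A3 has no stabilising substituent on its methylene carbon. A4 is a weak 2π partner whose flavone-bearing end is electron-poor. The late benzylic oxidation must choose C4 over C2, which is also benzylic and α to oxygen, in a molecule with electron-rich rings, and it adds steps.
- Comparison: the chosen plan has C4 at the ketone oxidation level from the start and closes its rings by polar steps with known counterparts.

**Alternative 3:** The cuts are four bonds of flavone ring A. Forward, irradiation of the pyranonyl diazomethyl ketone A6 would give a ketene by Wolff rearrangement. The ketene would add methoxyethyne A7, and the cyclobutenone would open and reclose onto pyranone C3 to give A8, with the 5-hydroxyl free and the 7-methoxy group in place.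
- Merits: the 5-hydroxyl and 7-methoxy groups are placed regiospecifically in one operation, and the peri hydroxyl is told apart from the other phenols without protecting-group steps.
- Weak points: the photochemical step comes at the end on a substrate holding the finished flavanone, whose aryl ketone absorbs and can open ring C or epimerise. The electrocyclisation must engage a C=C bond of a cross-conjugated pyranone. Preparing A6 needs an acid chloride next to the epimerisable C3.
- Comparison: this route spends its key step on the ring that can be bought (it is contained in 1) and leaves the stereodiad and the C3–aryl bond unsolved. The chosen plan spends its key step on flavanone ring A and takes the methoxy/hydroxyl pattern from 1.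

Key step: step 8

Assumptions: compounds 1, 3, 8 and 10, the zinc reagent of step 4, LiN(iPr)2 and Mg(OCH3)2 are taken as catalogue materials used as purchased. The catalyst of step 9 is the quinidine- or quinine-derived thiourea; the pseudoenantiomer that furnishes the configuration drawn is the one used.

## Route

Step 1
Reactants: 1 2',6'-dihydroxy-4'-methoxyacetophenone
Product: 2 1-[2-(benzyloxy)-6-hydroxy-4-methoxyphenyl]ethan-1-one
Conditions: BnBr (1.05 equiv), K2CO3, acetone, reflux
Reagents that add atoms: benzyl bromide, BrCc1ccccc1
Why: Williamson etherification; after the first benzylation the remaining hydroxyl is locked in a hydrogen bond to the acetyl carbonyl and resists a second alkylation under carbonate, so one equivalent of bromide should stop at the mono-ether.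

Step 2
Reactants: 2 1-[2-(benzyloxy)-6-hydroxy-4-methoxyphenyl]ethan-1-one; 3 4-(benzyloxy)-3-bromobenzaldehyde
Product: 4 (2E)-1-[2-(benzyloxy)-6-hydroxy-4-methoxyphenyl]-3-[4-(benzyloxy)-3-bromophenyl]prop-2-en-1-one
Conditions: KOH (50% aq.), EtOH/THF, rt
Reagents that add atoms: none
Why: Claisen–Schmidt condensation of a methyl ketone with a non-enolisable aldehyde; E1cB dehydration should give the E enone, and any partial ring closure at this stage is harmless because step 3 converts both forms to the flavone.

Step 3
Reactants: 4 (2E)-1-[2-(benzyloxy)-6-hydroxy-4-methoxyphenyl]-3-[4-(benzyloxy)-3-bromophenyl]prop-2-en-1-one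
Product: 5 5-(benzyloxy)-2-[4-(benzyloxy)-3-bromophenyl]-7-methoxy-4H-chromen-4-one
Conditions: I2 (10 mol %), DMSO, 120 °C
Reagents that add atoms: none
Why: Iodine-catalysed oxidative cyclisation of a 2'-hydroxychalcone (oxa-Michael closure, iodination α to the ketone, loss of HI, with DMSO re-oxidising the iodide); benzyl ethers and the aryl bromide should be inert.

Step 4
Reactants: 5 5-(benzyloxy)-2-[4-(benzyloxy)-3-bromophenyl]-7-methoxy-4H-chromen-4-one
Product: 6 ethyl 2-{2-(benzyloxy)-5-[5-(benzyloxy)-7-methoxy-4-oxo-4H-chromen-2-yl]phenyl}acetate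
Conditions: BrZnCH2CO2Et (2 equiv), Pd2(dba)3 (tris(dibenzylideneacetone)dipalladium, 2.5 mol %), XPhos (2-dicyclohexylphosphino-2',4',6'-triisopropylbiphenyl, 10 mol %), THF, 50 °C
Reagents that add atoms: (2-ethoxy-2-oxoethyl)zinc bromide, CCOC(=O)C[Zn]Br
Why: Negishi-type α-arylation with a Reformatsky reagent (oxidative addition of zerovalent palladium to the aryl bromide, transmetalation, reductive elimination); the near-neutral zinc enolate should leave the flavone carbonyl untouched.

Step 5
Reactants: 6 ethyl 2-{2-(benzyloxy)-5-[5-(benzyloxy)-7-methoxy-4-oxo-4H-chromen-2-yl]phenyl}acetate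
Product: 7 2-{2-(benzyloxy)-5-[5-(benzyloxy)-7-methoxy-4-oxo-4H-chromen-2-yl]phenyl}acetic acid
Conditions: LiOH, THF/MeOH/H2O, rt; then 1 M HCl
Reagents that add atoms: lithium hydroxide, [Li+].[OH-]
Why: Saponification of an unhindered arylacetic ester; the flavone ring should withstand dilute hydroxide at room temperature.

Step 6
Reactants: 7 2-{2-(benzyloxy)-5-[5-(benzyloxy)-7-methoxy-4-oxo-4H-chromen-2-yl]phenyl}acetic acid; 8 4-(benzyloxy)benzaldehyde
Product: 9 (2E)-2-{2-(benzyloxy)-5-[5-(benzyloxy)-7-methoxy-4-oxo-4H-chromen-2-yl]phenyl}-3-[4-(benzyloxy)phenyl]prop-2-enoic acid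
Conditions: Ac2O, Et3N, 120 °C; then H2O/THF, 60 °C; 1 M HCl
Reagents that add atoms: none
Why: Perkin condensation of an arylacetic acid with an aromatic aldehyde through the mixed anhydride enolate; elimination should place the carboxyl trans to the β-aryl group (E acid, aryl groups cis), the usual outcome for arylacetic acids.

Step 7
Reactants: 9 (2E)-2-{2-(benzyloxy)-5-[5-(benzyloxy)-7-methoxy-4-oxo-4H-chromen-2-yl]phenyl}-3-[4-(benzyloxy)phenyl]prop-2-enoic acid; 10 4-hydroxy-6-methyl-2H-pyran-2-one
Product: 12 6-[(3E)-3-{2-(benzyloxy)-5-[5-(benzyloxy)-7-methoxy-4-oxo-4H-chromen-2-yl]phenyl}-4-[4-(benzyloxy)phenyl]-2-oxobut-3-en-1-yl]-4-hydroxy-2H-pyran-2-one, via acyl imidazole 11 (not isolated)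
Conditions: 9, CDI (1.1 equiv), THF, rt; separately 10 (3.5 equiv), LiN(iPr)2 (LDA, 7.2 equiv), THF, −78 °C; solution of 11 added, −78 to −20 °C; 1 M HCl
Reagents that add atoms: 1,1'-carbonyldiimidazole, O=C(n1ccnc1)n1ccnc1 (imidazolyl group of 11 only; no atom of it remains in 12)
Why: C-acylation of the dilithio dianion of 10 at its methyl carbon, the more basic site; 11 has no enolisable hydrogen and its β-carbon is buried between two aryl groups, so attack at the acyl carbon should prevail, and the excess dianion absorbs the imidazole and the acidic product.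

Step 8
Reactants: 12 6-[(3E)-3-{2-(benzyloxy)-5-[5-(benzyloxy)-7-methoxy-4-oxo-4H-chromen-2-yl]phenyl}-4-[4-(benzyloxy)phenyl]-2-oxobut-3-en-1-yl]-4-hydroxy-2H-pyran-2-one
Product: 14 (2E)-2-{2-(benzyloxy)-5-[5-(benzyloxy)-7-methoxy-4-oxo-4H-chromen-2-yl]phenyl}-3-[4-(benzyloxy)phenyl]-1-(2,4,6-trihydroxyphenyl)prop-2-en-1-one, via triketo ester 13 (not isolated)
Conditions: Mg(OCH3)2 (8 equiv), dry MeOH/THF, 60 °C; poured into ice-cold 1 M HCl; crude 14 used at once
Reagents that add atoms: magnesium methoxide, CO[Mg]OC (methoxy group of 13 only; no atom of it remains in 14)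
Why: Methoxide adds to the lactone carbonyl of 12 and opens the ring to the magnesium-chelated triketo ester 13, in which each 1,3-dicarbonyl pair is held as an enolate. The carbon between the enone ketone and the next ketone then attacks the ester carbonyl (Claisen condensation, 6-exo-trig), methoxide leaves, and enolisation of the cyclohexanetrione aromatises ring A, which makes the closure irreversible. The closest known reaction type is the magnesium alkoxide-induced Claisen cyclisation of 3,5,7-triketo esters and of 6-(2-oxoalkyl)-4-hydroxy-2-pyrones to acylphloroglucinols, the laboratory counterpart of the chalcone synthase folding. The step forms the C4a–C5 bond and no stereocentre. It needs Claisen folding in preference to the aldol folding that would give a resorcylate: the aldol path must attack the enone ketone, which is conjugated and flanked by the ortho-substituted α-aryl group, whereas the ester is unhindered, and magnesium chelation holds the chain in the shape for C-acylation. It also needs ring C to stay open: in excess alkoxide the product is expected to rest as its magnesium phenoxide, in which the open chalcone form is favoured, and the cold acidic quench should then deliver 14. Benzyl ethers, the flavone and the 7-methoxy group should be inert to magnesium methoxide at this temperature.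

Step 9
Reactants: 14 (2E)-2-{2-(benzyloxy)-5-[5-(benzyloxy)-7-methoxy-4-oxo-4H-chromen-2-yl]phenyl}-3-[4-(benzyloxy)phenyl]-1-(2,4,6-trihydroxyphenyl)prop-2-en-1-one
Product: 15 (2S,3R)-3-{2-(benzyloxy)-5-[5-(benzyloxy)-7-methoxy-4-oxo-4H-chromen-2-yl]phenyl}-2-[4-(benzyloxy)phenyl]-5,7-dihydroxy-2,3-dihydro-4H-chromen-4-one
Conditions: 1-[3,5-bis(trifluoromethyl)phenyl]-3-(6'-methoxycinchonan-9-yl)thiourea (20 mol %) in the 9-epi-quinidine or 9-epi-quinine form, whichever leads to the 2S series, toluene/THF, −20 °C; filtered through silica gel
Reagents that add atoms: none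
Why: Proposed new method: the quinuclidine of the catalyst deprotonates a ring A hydroxyl of 14 while the thiourea binds the enone carbonyl, so the ortho phenoxide should add to the β-carbon from one face within the ion pair and set C2 (the 2S sense is to be confirmed); either ortho hydroxyl gives the same ring, and C3, created by protonation of the α-aryl enolate, should equilibrate under the amine to the trans 3R arrangement with both aryl groups equatorial. The closest known reaction type is the cinchona thiourea-catalysed enantioselective oxa-Michael cyclisation of 2'-hydroxychalcones, known for the parent and the α-alkoxycarbonyl series but not for an α-aryl chalcone with a free trihydroxyphenyl ring; the α-aryl group stabilises the developing enolate much as the ester does there.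

Step 10
Reactants: 15 (2S,3R)-3-{2-(benzyloxy)-5-[5-(benzyloxy)-7-methoxy-4-oxo-4H-chromen-2-yl]phenyl}-2-[4-(benzyloxy)phenyl]-5,7-dihydroxy-2,3-dihydro-4H-chromen-4-one
Product: 16 (2S,3R)-5,7-dihydroxy-3-[2-hydroxy-5-(5-hydroxy-7-methoxy-4-oxo-4H-chromen-2-yl)phenyl]-2-(4-hydroxyphenyl)-2,3-dihydro-4H-chromen-4-one
Conditions: H2 (1 atm), 10% Pd/C (palladium on carbon), EtOAc/MeOH, rt; stopped after uptake of three equivalents
Reagents that add atoms: none
Why: Hydrogenolysis of three aryl benzyl ethers under neutral conditions, so C2 and C3 are not exposed to acid or base; the flavone double bond and the chelated aryl ketones reduce much more slowly and should survive if the reaction is stopped at the calculated uptake.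

## Compound list

1 | 1-(2,6-dihydroxy-4-methoxyphenyl)ethan-1-one (2',6'-dihydroxy-4'-methoxyacetophenone) | CC(=O)c1c(O)cc(OC)cc1O | starting material
2 | 1-[2-(benzyloxy)-6-hydroxy-4-methoxyphenyl]ethan-1-one | CC(=O)c1c(O)cc(OC)cc1OCc1ccccc1 | intermediate
3 | 4-(benzyloxy)-3-bromobenzaldehyde | O=Cc1ccc(OCc2ccccc2)c(Br)c1 | starting material
4 | (2E)-1-[2-(benzyloxy)-6-hydroxy-4-methoxyphenyl]-3-[4-(benzyloxy)-3-bromophenyl]prop-2-en-1-one | O=C(/C=C/c1ccc(OCc2ccccc2)c(Br)c1)c1c(O)cc(OC)cc1OCc1ccccc1 | intermediate
5 | 5-(benzyloxy)-2-[4-(benzyloxy)-3-bromophenyl]-7-methoxy-4H-chromen-4-one | COc1cc(OCc2ccccc2)c2c(=O)cc(-c3ccc(OCc4ccccc4)c(Br)c3)oc2c1 | intermediate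
6 | ethyl 2-{2-(benzyloxy)-5-[5-(benzyloxy)-7-methoxy-4-oxo-4H-chromen-2-yl]phenyl}acetate | CCOC(=O)Cc1cc(-c2cc(=O)c3c(OCc4ccccc4)cc(OC)cc3o2)ccc1OCc1ccccc1 | intermediate
7 | 2-{2-(benzyloxy)-5-[5-(benzyloxy)-7-methoxy-4-oxo-4H-chromen-2-yl]phenyl}acetic acid | OC(=O)Cc1cc(-c2cc(=O)c3c(OCc4ccccc4)cc(OC)cc3o2)ccc1OCc1ccccc1 | intermediate
8 | 4-(benzyloxy)benzaldehyde | O=Cc1ccc(OCc2ccccc2)cc1 | starting material
9 | (2E)-2-{2-(benzyloxy)-5-[5-(benzyloxy)-7-methoxy-4-oxo-4H-chromen-2-yl]phenyl}-3-[4-(benzyloxy)phenyl]prop-2-enoic acid | OC(=O)/C(c1cc(-c2cc(=O)c3c(OCc4ccccc4)cc(OC)cc3o2)ccc1OCc1ccccc1)=C/c1ccc(OCc2ccccc2)cc1 | intermediate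
10 | 4-hydroxy-6-methyl-2H-pyran-2-one | Cc1cc(O)cc(=O)o1 | starting material
11 | (2E)-2-{2-(benzyloxy)-5-[5-(benzyloxy)-7-methoxy-4-oxo-4H-chromen-2-yl]phenyl}-3-[4-(benzyloxy)phenyl]-1-(1H-imidazol-1-yl)prop-2-en-1-one | O=C(n1ccnc1)/C(c1cc(-c2cc(=O)c3c(OCc4ccccc4)cc(OC)cc3o2)ccc1OCc1ccccc1)=C/c1ccc(OCc2ccccc2)cc1 | intermediate
12 | 6-[(3E)-3-{2-(benzyloxy)-5-[5-(benzyloxy)-7-methoxy-4-oxo-4H-chromen-2-yl]phenyl}-4-[4-(benzyloxy)phenyl]-2-oxobut-3-en-1-yl]-4-hydroxy-2H-pyran-2-one | O=c1cc(O)cc(CC(=O)/C(c2cc(-c3cc(=O)c4c(OCc5ccccc5)cc(OC)cc4o3)ccc2OCc2ccccc2)=C/c2ccc(OCc3ccccc3)cc2)o1 | intermediate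
13 | methyl (8E)-8-{2-(benzyloxy)-5-[5-(benzyloxy)-7-methoxy-4-oxo-4H-chromen-2-yl]phenyl}-9-[4-(benzyloxy)phenyl]-3,5,7-trioxonon-8-enoate | COC(=O)CC(=O)CC(=O)CC(=O)/C(c1cc(-c2cc(=O)c3c(OCc4ccccc4)cc(OC)cc3o2)ccc1OCc1ccccc1)=C/c1ccc(OCc2ccccc2)cc1 | intermediate
14 | (2E)-2-{2-(benzyloxy)-5-[5-(benzyloxy)-7-methoxy-4-oxo-4H-chromen-2-yl]phenyl}-3-[4-(benzyloxy)phenyl]-1-(2,4,6-trihydroxyphenyl)prop-2-en-1-one | O=C(c1c(O)cc(O)cc1O)/C(c1cc(-c2cc(=O)c3c(OCc4ccccc4)cc(OC)cc3o2)ccc1OCc1ccccc1)=C/c1ccc(OCc2ccccc2)cc1 | intermediate
15 | (2S,3R)-3-{2-(benzyloxy)-5-[5-(benzyloxy)-7-methoxy-4-oxo-4H-chromen-2-yl]phenyl}-2-[4-(benzyloxy)phenyl]-5,7-dihydroxy-2,3-dihydro-4H-chromen-4-one | COc1cc(OCc2ccccc2)c2c(=O)cc(-c3ccc(OCc4ccccc4)c([C@H]4C(=O)c5c(O)cc(O)cc5O[C@@H]4c4ccc(OCc5ccccc5)cc4)c3)oc2c1 | intermediate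
16 | (2S,3R)-5,7-dihydroxy-3-[2-hydroxy-5-(5-hydroxy-7-methoxy-4-oxo-4H-chromen-2-yl)phenyl]-2-(4-hydroxyphenyl)-2,3-dihydro-4H-chromen-4-one | COc1cc(O)c2c(=O)cc(-c3ccc(O)c([C@H]4C(=O)c5c(O)cc(O)cc5O[C@@H]4c4ccc(O)cc4)c3)oc2c1 | target

## Step count and least certain steps

Total step count: 10. Longest linear sequence: 10 steps (1 to 16); the partners 3, 8 and 10 are purchased.

**Step 9 (bears the label "Proposed new method:").**
- What may go wrong: uncatalysed background ring closure, competitive ionisation of the most acidic para hydroxyl (which may hold the catalyst in an unproductive ion pair), and erosion of C2 by reversible ring opening through the chalcone would each lower the enantiomeric purity. The sense of induction is not secured in advance.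
- Fallback (known chemistry): from 14, ring closure without a chiral catalyst (NaOAc, EtOH, reflux) should give 15 together with its enantiomer, the (2R,3S)-flavanone F1, as the racemic trans compound. Preparative chromatography on a chiral stationary phase separates the two, and F1 is returned to the equilibrium through 14 with base and recycled. The fallback sets out from 14 and comes back at 15.

**Step 8 (key step).**
- What may go wrong: aldol folding onto the enone ketone to a resorcylate; oxa-Michael addition of a diketone enol to the enone inside the chain; retro-Claisen cleavage by methoxide; premature closure of ring C to racemic flavanone before or during the quench. The last is reversible: excess base re-opens the ring and cold acid returns the chalcone.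
- Fallback: the acyl group is delivered to a preformed ring A. Acid 9 is activated as 11 as in step 7. 1,3,5-Tris(methoxymethoxy)benzene F2 (from phloroglucinol, MOMCl and iPr2NEt) is lithiated between two ether groups (n-C4H9Li, THF, 0 °C) and added to 11 at −78 °C to give the tris(methoxymethyl) ether of the chalcone F3. HCl in MeOH/THF at room temperature should remove the three acetals and leave the benzyl ethers. The fallback sets out from 9 and comes back at 14.

**Step 7.**
- What may go wrong: acylation at the ring oxygen or at C3 of the pyrone instead of the methyl carbon, quenching of the dianion by the acidic product, or sluggish reaction of the hindered acyl donor.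
- Fallback: an open-chain nucleophile replaces the pyrone. The trianion of methyl 3,5-dioxohexanoate (a catalogue compound; LiN(iPr)2, 3.3 equiv, THF, −78 to 0 °C) is acylated at its terminal methyl carbon by 11 to give triketo ester 13, now isolated, which is cyclised under the conditions of step 8. The fallback sets out from 9 and comes back at 13; pyrone 12 is then bypassed.

**Step 6.**
- What may go wrong: slow condensation with the electron-rich aldehyde, decarboxylation of the product at the temperature required, and formation of a geometric mixture.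
- Fallback: the Cα–aryl bond is made by cross-coupling from bromide 5, replacing steps 4 to 6. Miyaura borylation (B2pin2, PdCl2(dppf), KOAc, dioxane, 90 °C) gives the pinacol boronate F4. Aldehyde 8 and Ph3P=C(Br)CO2CH3 (Wittig reaction) give methyl (2Z)-3-[4-(benzyloxy)phenyl]-2-bromoprop-2-enoate F5. Suzuki–Miyaura coupling of F4 with F5 (Pd(PPh3)4, zerovalent palladium, K2CO3, dioxane/H2O, 80 °C) should give with retention the E diarylacrylate methyl ester F6, and LiOH hydrolysis gives 9. The fallback sets out from 5 and 8 and comes back at 9.

## Further compounds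

F1 | step 9 | (2R,3S)-3-{2-(benzyloxy)-5-[5-(benzyloxy)-7-methoxy-4-oxo-4H-chromen-2-yl]phenyl}-2-[4-(benzyloxy)phenyl]-5,7-dihydroxy-2,3-dihydro-4H-chromen-4-one (enantiomer of 15) | COc1cc(OCc2ccccc2)c2c(=O)cc(-c3ccc(OCc4ccccc4)c([C@@H]4C(=O)c5c(O)cc(O)cc5O[C@H]4c4ccc(OCc5ccccc5)cc4)c3)oc2c1
F2 | step 8 | 1,3,5-tris(methoxymethoxy)benzene | COCOc1cc(OCOC)cc(OCOC)c1
F3 | step 8 | (2E)-2-{2-(benzyloxy)-5-[5-(benzyloxy)-7-methoxy-4-oxo-4H-chromen-2-yl]phenyl}-3-[4-(benzyloxy)phenyl]-1-[2,4,6-tris(methoxymethoxy)phenyl]prop-2-en-1-one | COCOc1cc(OCOC)c(C(=O)/C(c2cc(-c3cc(=O)c4c(OCc5ccccc5)cc(OC)cc4o3)ccc2OCc2ccccc2)=C/c2ccc(OCc3ccccc3)cc2)c(OCOC)c1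
F0 | step 7 | none | none
F4 | step 6 | 5-(benzyloxy)-2-[4-(benzyloxy)-3-(4,4,5,5-tetramethyl-1,3,2-dioxaborolan-2-yl)phenyl]-7-methoxy-4H-chromen-4-one | COc1cc(OCc2ccccc2)c2c(=O)cc(-c3ccc(OCc4ccccc4)c(B4OC(C)(C)C(C)(C)O4)c3)oc2c1
F5 | step 6 | methyl (2Z)-3-[4-(benzyloxy)phenyl]-2-bromoprop-2-enoate | COC(=O)/C(Br)=C/c1ccc(OCc2ccccc2)cc1
F6 | step 6 | methyl (2E)-2-{2-(benzyloxy)-5-[5-(benzyloxy)-7-methoxy-4-oxo-4H-chromen-2-yl]phenyl}-3-[4-(benzyloxy)phenyl]prop-2-enoate | COC(=O)/C(c1cc(-c2cc(=O)c3c(OCc4ccccc4)cc(OC)cc3o2)ccc1OCc1ccccc1)=C/c1ccc(OCc2ccccc2)cc1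
A1 | alternative 1 | 2-diazo-1-{2-[(4-tert-butyldimethylsilyloxybenzyl)oxy]-4,6-bis(tert-butyldimethylsilyloxy)phenyl}-2-{2-(tert-butyldimethylsilyloxy)-5-[5-(tert-butyldimethylsilyloxy)-7-methoxy-4-oxo-4H-chromen-2-yl]phenyl}ethan-1-one | COc1cc(O[Si](C)(C)C(C)(C)C)c2c(=O)cc(-c3ccc(O[Si](C)(C)C(C)(C)C)c(C(=[N+]=[N-])C(=O)c4c(O[Si](C)(C)C(C)(C)C)cc(O[Si](C)(C)C(C)(C)C)cc4OCc4ccc(O[Si](C)(C)C(C)(C)C)cc4)c3)oc2c1
A2 | alternative 1 | penta(tert-butyldimethylsilyl) ether of the target, (2S,3R) | COc1cc(O[Si](C)(C)C(C)(C)C)c2c(=O)cc(-c3ccc(O[Si](C)(C)C(C)(C)C)c([C@H]4C(=O)c5c(O[Si](C)(C)C(C)(C)C)cc(O[Si](C)(C)C(C)(C)C)cc5O[C@@H]4c4ccc(O[Si](C)(C)C(C)(C)C)cc4)c3)oc2c1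
A3 | alternative 2 | 2-(hydroxymethyl)-3,5-bis(methoxymethoxy)phenol | OCc1c(O)cc(OCOC)cc1OCOC
A4 | alternative 2 | 2-[(E)-2-(4-hydroxyphenyl)ethenyl]-4-[7-methoxy-5-(methoxymethoxy)-4-oxo-4H-chromen-2-yl]phenyl acetate | COc1cc(OCOC)c2c(=O)cc(-c3ccc(OC(C)=O)c(/C=C/c4ccc(O)cc4)c3)oc2c1
A5 | alternative 2 | trans-(2S,3R)-2,3-diarylchroman carrying the flavone unit: 2-[(2S,3R)-2-(4-hydroxyphenyl)-5,7-bis(methoxymethoxy)chroman-3-yl]-4-[7-methoxy-5-(methoxymethoxy)-4-oxo-4H-chromen-2-yl]phenyl acetate | COc1cc(OCOC)c2c(=O)cc(-c3ccc(OC(C)=O)c([C@H]4Cc5c(OCOC)cc(OCOC)cc5O[C@@H]4c4ccc(O)cc4)c3)oc2c1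
A6 | alternative 3 | 2-(diazoacetyl)-6-{4-(methoxymethoxy)-3-[(2S,3R)-5,7-bis(methoxymethoxy)-2-[4-(methoxymethoxy)phenyl]-4-oxochroman-3-yl]phenyl}-4H-pyran-4-one | [N-]=[N+]=CC(=O)c1cc(=O)cc(-c2ccc(OCOC)c([C@H]3C(=O)c4c(OCOC)cc(OCOC)cc4O[C@@H]3c3ccc(OCOC)cc3)c2)o1
A7 | alternative 3 | methoxyethyne | COC#C
A8 | alternative 3 | target with four methoxymethyl ethers and the flavone 5-hydroxyl free, (2S,3R) | COc1cc(O)c2c(=O)cc(-c3ccc(OCOC)c([C@H]4C(=O)c5c(OCOC)cc(OCOC)cc5O[C@@H]4c4ccc(OCOC)cc4)c3)oc2c1
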